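**Retrosynthetic overview**
1. C8'=C9' (Z): Z-selective cross-metathesis of the resorcylic acid alkene 8 (masked in the flask as its TMS derivative) with (R)-oct-1-en-3-yl acetate 2.
2. C10'–O bond and the only stereocentre: enantioselective branched allylic C–H acetoxylation of oct-1-ene 1 with acetic acid (key step).
3. ArCH2–CH2 bond: lateral lithiation of methyl 2,4-dimethoxy-6-methylbenzoate 3 and alkylation with 8-bromooct-1-ene 4, then global O-demethylation.
4. No ring is formed; the benzene ring is bought with 3.

Assumption: side-chain carbons are numbered C1'–C15' from the ring, C10' is R as read from the SMILES, and L* in step 1 is whichever ligand antipode screening shows to give R.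

**Step 1**
Reactants: 1 oct-1-ene
Product: 2 (R)-oct-1-en-3-yl acetate
Conditions: Pd2(dba)3 (2.5 mol%), chiral 3,3'-diaryl-H8-BINOL phosphoramidite L* (10 mol%), 2,5-dimethyl-1,4-benzoquinone (1.2 equiv), AcOH (3 equiv), MTBE, 40 °C
Reagents that add atoms: acetic acid, CC(=O)O
Why: Proposed new method: an enantioselective branched allylic C–H acetoxylation in which Pd(0)/L* and the quinone cleave the allylic C–H bond of 1 by concerted proton/two-electron transfer to give (π-allyl)Pd(L*)(OAc), whose κ1-acetate then forms the C3–O bond by an inner-sphere seven-membered (3,3'-type) reductive elimination from the η1-allyl form with Pd on the CH2 terminus, so the ester is branched and the ligand pocket selects the allyl face (R at C3, checked by chiral GC against authentic material); the closest known reaction types are the Pd/bis-sulfoxide branched allylic C–H acetoxylation (racemic or modest ee) and the Pd/phosphoramidite/quinone enantioselective allylic C–H alkylation.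

**Step 2**
Reactants: 3 methyl 2,4-dimethoxy-6-methylbenzoate; 4 8-bromooct-1-ene
Product: 6 methyl 2,4-dimethoxy-6-(non-8-en-1-yl)benzoate, via benzylic lithium species 5 (not isolated)
Conditions: LDA (1.15 equiv), THF, −78 °C; then 4 (1.3 equiv), DMPU, −78 → 0 °C
Reagents that add atoms: none
Why: Lateral lithiation of the o-toluate gives the ester-stabilised benzylic anion 5, and SN2 alkylation with the primary bromide installs the nine-carbon ω-alkenyl chain; no stereocentre is involved.

**Step 3**
Reactants: 6 methyl 2,4-dimethoxy-6-(non-8-en-1-yl)benzoate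
Product: 8 2,4-dihydroxy-6-(non-8-en-1-yl)benzoic acid, via tris(dibromoboryl) intermediate 7 (not isolated)
Conditions: BBr3 (6 equiv), CH2Cl2, −78 °C → rt, 16 h; then ice/H2O, 0 °C
Reagents that add atoms: none
Why: Lewis-acid dealkylation: BBr3 cleaves both aryl methyl ethers and the methyl ester by bromide attack at methyl, so the di-ortho-substituted ester is no obstacle, while the isolated terminal alkene is not attacked and the cold work-up avoids decarboxylation.

**Step 4**
Reactants: 8 2,4-dihydroxy-6-(non-8-en-1-yl)benzoic acid; 2 (R)-oct-1-en-3-yl acetate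
Product: 11 6-[(8Z,10R)-10-acetoxypentadec-8-en-1-yl]-2,4-dihydroxybenzoic acid, via tris-TMS acid 9 (not isolated), via tris-TMS cross-metathesis product 10 (not isolated)
Conditions: (i) HMDS, cat. TMSCl, THF, 50 °C, then evaporate; (ii) 2 (3 equiv), cyclometalated Ru nitrato Z-selective catalyst (N-adamantyl/N-2,6-iPr2C6H3 NHC, 5 mol%), THF, 35 °C, static vacuum; (iii) 5% aq. citric acid/THF, rt
Reagents that add atoms: none
Why: Transient O-silylation keeps the acid and phenols away from the Ru carboxylate-type catalyst, Z-selective olefin cross-metathesis joins the two terminal alkenes with loss of ethylene, and mild aqueous acid removes the TMS groups without touching the allylic acetate; the C10' stereocentre from 2 is not involved.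

**Compound list**
1 | oct-1-ene | C=CCCCCCC | starting material
2 | (R)-oct-1-en-3-yl acetate | CCCCC[C@H](C=C)OC(C)=O | intermediate
3 | methyl 2,4-dimethoxy-6-methylbenzoate | COC(=O)c1c(C)cc(OC)cc1OC | starting material
4 | 8-bromooct-1-ene | C=CCCCCCCBr | starting material
5 | methyl 2-(lithiomethyl)-4,6-dimethoxybenzoate (benzylic lithium species) | [Li]Cc1cc(OC)cc(OC)c1C(=O)OC | intermediate
6 | methyl 2,4-dimethoxy-6-(non-8-en-1-yl)benzoate | COC(=O)c1c(OC)cc(OC)cc1CCCCCCCC=C | intermediate
7 | dibromoboryl 2,4-bis(dibromoboryloxy)-6-(non-8-en-1-yl)benzoate (idealised O–B intermediate) | BrB(Br)OC(=O)c1c(OB(Br)Br)cc(OB(Br)Br)cc1CCCCCCCC=C | intermediate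
8 | 2,4-dihydroxy-6-(non-8-en-1-yl)benzoic acid | OC(=O)c1c(O)cc(O)cc1CCCCCCCC=C | intermediate
9 | trimethylsilyl 6-(non-8-en-1-yl)-2,4-bis(trimethylsilyloxy)benzoate | C[Si](C)(C)OC(=O)c1c(O[Si](C)(C)C)cc(O[Si](C)(C)C)cc1CCCCCCCC=C | intermediate
10 | trimethylsilyl 6-[(8Z,10R)-10-acetoxypentadec-8-en-1-yl]-2,4-bis(trimethylsilyloxy)benzoate | CCCCC[C@H](/C=C\CCCCCCCc1cc(O[Si](C)(C)C)cc(O[Si](C)(C)C)c1C(=O)O[Si](C)(C)C)OC(C)=O | intermediate
11 | 6-[(8Z,10R)-10-acetoxypentadec-8-en-1-yl]-2,4-dihydroxybenzoic acid (CNP0288291.1) | CCCCC[C@H](/C=C\CCCCCCCc1cc(O)cc(O)c1C(=O)O)OC(C)=O | target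

**Totals**
Total step count: 4. Longest linear sequence: 3 steps (3 → 6 → 8 → 11).

**Three steps most likely to fail**

Step 1 (proposed new step). The risks are linear acetate formation by outer-sphere attack, low ee, and re-ionisation of the branched product by Pd(0). The fallback uses known chemistry, sets out from 1 and comes back at 2. Racemic branched allylic C–H acetoxylation of 1 (Pd(OAc)2/1,2-bis(phenylsulfinyl)ethane, benzoquinone, AcOH, dioxane, 45 °C) gives racemic oct-1-en-3-yl acetate F1. Lipase hydrolysis (CAL-B, pH 7 buffer, 30 °C, to about 60% conversion) then removes the fast-reacting (S)-ester, as predicted by the Kazlauskas rule with vinyl as the medium group. The unreacted (R)-ester is 2.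

Step 4. The risks are slow metathesis of the secondary allylic acetate, homodimerisation of 9, and loss of Z-selectivity. The fallback replaces metathesis by a cis-selective Wittig olefination; it sets out from 3 and 2 and comes back at 11. Lateral lithiation of 3 as in step 2 and alkylation with excess 1,7-dibromoheptane gives methyl 2-(8-bromooctyl)-4,6-dimethoxybenzoate F3. PPh3 in refluxing MeCN gives the phosphonium bromide of the protected arene F4, and BBr3 (CH2Cl2, −78 °C → rt) gives [8-(2-carboxy-3,5-dihydroxyphenyl)octyl]triphenylphosphonium bromide F5. Ozonolysis of 2 (O3, CH2Cl2, −78 °C; Me2S) gives (R)-1-oxoheptan-2-yl acetate F6. Treating F5 with NaHMDS (4.1 equiv, THF/DMPU, −78 °C) gives the trisodium ylide F7, which reacts with F6 at −78 → 0 °C and gives 11 after citric acid work-up.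

Step 3. The risks are incomplete cleavage of the hindered methyl ester and HBr addition to the alkene during the long exposure to BBr3 at rt. The fallback removes the ester by saponification while the ring is still O-methylated and then cleaves only the ethers under milder conditions; it sets out from 6 and comes back at 8. KOH in DMSO/H2O at 110 °C gives 2,4-dimethoxy-6-(non-8-en-1-yl)benzoic acid F2. BBr3 (4 equiv, CH2Cl2, −78 → 0 °C) then gives 8.

**Further compounds**
F1 | step 1 | racemic oct-1-en-3-yl acetate | CCCCCC(C=C)OC(C)=O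
F2 | step 3 | 2,4-dimethoxy-6-(non-8-en-1-yl)benzoic acid | OC(=O)c1c(OC)cc(OC)cc1CCCCCCCC=C
F3 | step 4 | methyl 2-(8-bromooctyl)-4,6-dimethoxybenzoate | COC(=O)c1c(OC)cc(OC)cc1CCCCCCCCBr
F4 | step 4 | [8-(3,5-dimethoxy-2-(methoxycarbonyl)phenyl)octyl]triphenylphosphonium bromide | COC(=O)c1c(OC)cc(OC)cc1CCCCCCCC[P+](c1ccccc1)(c1ccccc1)c1ccccc1.[Br-]
F5 | step 4 | [8-(2-carboxy-3,5-dihydroxyphenyl)octyl]triphenylphosphonium bromide | OC(=O)c1c(O)cc(O)cc1CCCCCCCC[P+](c1ccccc1)(c1ccccc1)c1ccccc1.[Br-]
F6 | step 4 | (R)-1-oxoheptan-2-yl acetate | CCCCC[C@H](C=O)OC(C)=O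
F7 | step 4 | trisodium ylide of F5 | [Na+].[Na+].[Na+].[O-]C(=O)c1c([O-])cc([O-])cc1CCCCCCCC=P(c1ccccc1)(c1ccccc1)c1ccccc1
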